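The carbocycle (C4a, C5, C6, C7, C8, C8a) is disconnected at the C8–C8a bond and traced to a 2-acetoxycyclobutanol carried on C4a of a 3,4-dimethoxy-2-methylpyridine. Oxidative ring expansion turns the four-membered ring into the six-membered one in a single operation: the alkoxy radical opens to the C5 ketone and an α-acetoxy C8 radical, which closes onto C8a. The step exploits that C8 is oxygenated and sits on C8a, the carbon next to the ring nitrogen and the only free position beside C4a (C4 carries methoxy). The C5 ketone then takes the side chain; C8 is set by asymmetric transfer hydrogenation and relays its configuration to C5 in a final ionic hydrogenation.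

Key step: step 5

Remark: compounds 4, 5, 7, 8 and 11–13 are racemic (7, 11 and 12 also as diastereomer mixtures); this is harmless because C8 is planarised in step 7 and set in step 8, and C5 is ionised and set in step 12.

Step 1
Reactants: 1 3-methoxy-2-methylpyridin-4(1H)-one
Product: 2 5-bromo-3-methoxy-2-methylpyridin-4(1H)-one
Conditions: NBS, DMF, 0 °C to rt
Reagents that add atoms: N-bromosuccinimide, O=C1CCC(=O)N1Br
Why: The pyridone is a vinylogous amide, so electrophilic aromatic bromination should take place at C5, the only free carbon α to the carbonyl.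

Step 2
Reactants: 2 5-bromo-3-methoxy-2-methylpyridin-4(1H)-one
Product: 3 5-bromo-3,4-dimethoxy-2-methylpyridine
Conditions: MeI, Ag2CO3, toluene, 50 °C, dark
Reagents that add atoms: iodomethane, CI
Why: Silver-salt alkylation of the ambident pyridone is expected to go to oxygen, giving the 4-methoxypyridine that masks the later pyridone carbonyl.

Step 3
Reactants: 4 2-hydroxycyclobutan-1-one
Product: 5 2-oxocyclobutyl acetate
Conditions: Ac2O, pyridine, DMAP (cat.), CH2Cl2, 0 °C
Reagents that add atoms: acetic anhydride, CC(=O)OC(C)=O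
Why: DMAP-catalysed acylation of the secondary alcohol installs an ester that tolerates persulfate and marks the future C8 oxygen.

Step 4
Reactants: 3 5-bromo-3,4-dimethoxy-2-methylpyridine; 5 2-oxocyclobutyl acetate
Product: 7 2-(4,5-dimethoxy-6-methylpyridin-3-yl)-2-hydroxycyclobutyl acetate, via arylmagnesium chloride 6 (not isolated)
Conditions: iPrMgCl·LiCl, THF, 0 °C to rt; then 5, −40 °C; aq NH4Cl
Reagents that add atoms: none
Why: Bromine–magnesium exchange followed by 1,2-addition of the arylmagnesium to the strained, highly electrophilic cyclobutanone should outpace attack on the acetate at low temperature (Grignard addition); both diastereomers are used.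

Step 5
Reactants: 7 2-(4,5-dimethoxy-6-methylpyridin-3-yl)-2-hydroxycyclobutyl acetate
Product: 8 3,4-dimethoxy-2-methyl-5-oxo-5,6,7,8-tetrahydroquinolin-8-yl acetate
Conditions: AgNO3 (20 mol %), K2S2O8, TFA, MeCN/H2O (1:1), 45 °C
Reagents that add atoms: none
Why: Divalent silver formed from AgNO3 and persulfate should oxidise the tertiary cyclobutanol to its alkoxy radical, whose strain-driven β-scission toward the acetoxy-bearing carbon gives the C5 aryl ketone and a secondary α-acetoxyalkyl radical at the future C8; this radical adds to C8a of the protonated pyridine, and oxidation with loss of a proton restores the aromatic ring. The closest known reaction type is the silver- or manganese-mediated oxidative ring expansion of 1-arylcyclobutanols to 1-tetralones, here ended by an intramolecular Minisci-type addition. The one ring closed is the six-membered carbocycle, by attack of the C8 radical on the ring carbon ortho to C4a (6-endo-trig with respect to the C4a–C8a bond), so that the four cyclobutane carbons become C5–C8 and the ring grows by the two pyridine carbons. The new C8 stereocentre forms without control as the racemate, which is accepted because C8 is planarised in step 7 and set in step 8. The step needs regioselective β-scission, secured by the radical-stabilising acetoxy group and the secondary-versus-primary radical preference, and site-selective closure, secured because C4 is blocked by methoxy and C8a is the only free ortho position, the α-carbon of the pyridinium and next to the new ketone.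

Step 6
Reactants: 8 3,4-dimethoxy-2-methyl-5-oxo-5,6,7,8-tetrahydroquinolin-8-yl acetate; 9 (5-bromopentyl)benzene
Product: 12 3,4-dimethoxy-2-methyl-5-(5-phenylpentyl)-5,6,7,8-tetrahydroquinoline-5,8-diol, via (5-phenylpentyl)magnesium bromide 10 (not isolated), via tertiary alcohol acetate 11 (not isolated)
Conditions: 9, Mg, THF; CeCl3, −78 °C; then 8, −78 to 0 °C; then K2CO3, MeOH, rt
Reagents that add atoms: none
Why: Organocerium 1,2-addition should deliver the primary alkyl group to the hindered, enolisable aryl ketone without touching the ester, and methanolysis then frees the C8 alcohol; the new C5 carbinol centre is uncontrolled and is ionised later.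

Step 7
Reactants: 12 3,4-dimethoxy-2-methyl-5-(5-phenylpentyl)-5,6,7,8-tetrahydroquinoline-5,8-diol
Product: 13 5-hydroxy-3,4-dimethoxy-2-methyl-5-(5-phenylpentyl)-6,7-dihydroquinolin-8(5H)-one
Conditions: Dess–Martin periodinane, NaHCO3, CH2Cl2, 0 °C to rt
Reagents that add atoms: none
Why: Dess–Martin oxidation should convert only the secondary pyridyl carbinol, and with C5 fully substituted the 8-ketone cannot tautomerise to an aromatic 8-hydroxyquinoline.

Step 8
Reactants: 13 5-hydroxy-3,4-dimethoxy-2-methyl-5-(5-phenylpentyl)-6,7-dihydroquinolin-8(5H)-one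
Product: 14 (8R)-3,4-dimethoxy-2-methyl-5-(5-phenylpentyl)-5,6,7,8-tetrahydroquinoline-5,8-diol
Conditions: RuCl[(R,R)-TsDPEN](p-cymene) (1 mol %), HCO2H/Et3N (5:2), 30 °C
Reagents that add atoms: none
Why: Noyori asymmetric transfer hydrogenation should set C8 as R under catalyst control, by analogy with 1-tetralone and 2-acylpyridines, where the S,S catalyst gives the S carbinol; the remote racemic C5 centre should not interfere.

Step 9
Reactants: 14 (8R)-3,4-dimethoxy-2-methyl-5-(5-phenylpentyl)-5,6,7,8-tetrahydroquinoline-5,8-diol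
Product: 15 (8R)-3,4,8-trimethoxy-2-methyl-5-(5-phenylpentyl)-5,6,7,8-tetrahydroquinolin-5-ol
Conditions: NaH (1.05 equiv), MeI, THF, 0 °C
Reagents that add atoms: iodomethane, CI
Why: Williamson etherification should take the more acidic and less hindered secondary alkoxide; a methylated tertiary oxygen would ionise just as well in step 12.

Step 10
Reactants: 15 (8R)-3,4,8-trimethoxy-2-methyl-5-(5-phenylpentyl)-5,6,7,8-tetrahydroquinolin-5-ol
Product: 16 (8R)-5-hydroxy-3,4,8-trimethoxy-2-methyl-5-(5-phenylpentyl)-5,6,7,8-tetrahydroquinoline 1-oxide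
Conditions: mCPBA, CH2Cl2, 0 °C to rt
Reagents that add atoms: 3-chloroperbenzoic acid, OOC(=O)c1cccc(Cl)c1
Why: Peracid N-oxidation of the electron-rich pyridine should proceed without touching the ethers, the tertiary alcohol or the phenyl ring.

Step 11
Reactants: 16 (8R)-5-hydroxy-3,4,8-trimethoxy-2-methyl-5-(5-phenylpentyl)-5,6,7,8-tetrahydroquinoline 1-oxide
Product: 18 (8R)-5-hydroxy-1,3,8-trimethoxy-2-methyl-5-(5-phenylpentyl)-5,6,7,8-tetrahydroquinolin-4(1H)-one, via N-methoxypyridinium iodide 17 (not isolated)
Conditions: MeI (excess), MeCN, 90 °C, sealed tube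
Reagents that add atoms: iodomethane, CI
Why: O-methylation of the N-oxide gives the N-methoxypyridinium salt, and iodide then removes the activated 4-O-methyl group by SN2 to leave the pyridone (alkyl-halide-mediated rearrangement of a 4-alkoxypyridine N-oxide to a 1-alkoxy-4-pyridone, a Hilbert–Johnson-type transposition).

Step 12
Reactants: 18 (8R)-5-hydroxy-1,3,8-trimethoxy-2-methyl-5-(5-phenylpentyl)-5,6,7,8-tetrahydroquinolin-4(1H)-one
Product: 19 Waltherione H, (5S,8R)-1,3,8-trimethoxy-2-methyl-5-(5-phenylpentyl)-5,6,7,8-tetrahydroquinolin-4(1H)-one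
Conditions: Et3SiH, TFA, CH2Cl2, −20 to 0 °C
Reagents that add atoms: none
Why: Ionic hydrogenation: acid ionises the tertiary C5 alcohol to a cation stabilised through the vinylogous amide (C5=C4a–C8a=N+), and because peri strain with N–OMe holds the C8 methoxy pseudoaxial, the silane should deliver hydride axially to the opposite face, placing the side chain cis to the methoxy group (5S).

Compound list
1 | 3-methoxy-2-methylpyridin-4(1H)-one | COc1c(C)[nH]ccc1=O | starting material
2 | 5-bromo-3-methoxy-2-methylpyridin-4(1H)-one | COc1c(C)[nH]cc(Br)c1=O | intermediate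
3 | 5-bromo-3,4-dimethoxy-2-methylpyridine | COc1c(C)ncc(Br)c1OC | intermediate
4 | 2-hydroxycyclobutan-1-one (racemic) | O=C1CCC1O | starting material
5 | 2-oxocyclobutyl acetate (racemic) | CC(=O)OC1CCC1=O | intermediate
6 | (4,5-dimethoxy-6-methylpyridin-3-yl)magnesium chloride, LiCl complex | COc1c(C)ncc([Mg]Cl)c1OC | intermediate (not isolated)
7 | 2-(4,5-dimethoxy-6-methylpyridin-3-yl)-2-hydroxycyclobutyl acetate (racemic, both diastereomers) | COc1c(C)ncc(c1OC)C1(O)CCC1OC(C)=O | intermediate
8 | 3,4-dimethoxy-2-methyl-5-oxo-5,6,7,8-tetrahydroquinolin-8-yl acetate (racemic) | COc1c(C)nc2c(c1OC)C(=O)CCC2OC(C)=O | intermediate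
9 | (5-bromopentyl)benzene | BrCCCCCc1ccccc1 | starting material
10 | (5-phenylpentyl)magnesium bromide | Br[Mg]CCCCCc1ccccc1 | intermediate (not isolated)
11 | 5-hydroxy-3,4-dimethoxy-2-methyl-5-(5-phenylpentyl)-5,6,7,8-tetrahydroquinolin-8-yl acetate (racemic, both diastereomers) | COc1c(C)nc2c(c1OC)C(O)(CCCCCc1ccccc1)CCC2OC(C)=O | intermediate (not isolated)
12 | 3,4-dimethoxy-2-methyl-5-(5-phenylpentyl)-5,6,7,8-tetrahydroquinoline-5,8-diol (racemic, both diastereomers) | COc1c(C)nc2c(c1OC)C(O)(CCCCCc1ccccc1)CCC2O | intermediate
13 | 5-hydroxy-3,4-dimethoxy-2-methyl-5-(5-phenylpentyl)-6,7-dihydroquinolin-8(5H)-one (racemic) | COc1c(C)nc2c(c1OC)C(O)(CCCCCc1ccccc1)CCC2=O | intermediate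
14 | (8R)-3,4-dimethoxy-2-methyl-5-(5-phenylpentyl)-5,6,7,8-tetrahydroquinoline-5,8-diol (both C5 epimers) | COc1c(C)nc2c(c1OC)C(O)(CCCCCc1ccccc1)CC[C@H]2O | intermediate
15 | (8R)-3,4,8-trimethoxy-2-methyl-5-(5-phenylpentyl)-5,6,7,8-tetrahydroquinolin-5-ol (both C5 epimers) | COc1c(C)nc2c(c1OC)C(O)(CCCCCc1ccccc1)CC[C@H]2OC | intermediate
16 | (8R)-5-hydroxy-3,4,8-trimethoxy-2-methyl-5-(5-phenylpentyl)-5,6,7,8-tetrahydroquinoline 1-oxide (both C5 epimers) | COc1c(C)[n+]([O-])c2c(c1OC)C(O)(CCCCCc1ccccc1)CC[C@H]2OC | intermediate
17 | (8R)-5-hydroxy-1,3,4,8-tetramethoxy-2-methyl-5-(5-phenylpentyl)-5,6,7,8-tetrahydroquinolin-1-ium iodide | COc1c(C)[n+](OC)c2c(c1OC)C(O)(CCCCCc1ccccc1)CC[C@H]2OC.[I-] | intermediate (not isolated)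
18 | (8R)-5-hydroxy-1,3,8-trimethoxy-2-methyl-5-(5-phenylpentyl)-5,6,7,8-tetrahydroquinolin-4(1H)-one (both C5 epimers) | COc1c(C)n(OC)c2c(c1=O)C(O)(CCCCCc1ccccc1)CC[C@H]2OC | intermediate
19 | Waltherione H, (5S,8R)-1,3,8-trimethoxy-2-methyl-5-(5-phenylpentyl)-5,6,7,8-tetrahydroquinolin-4(1H)-one | COc1c(C)n(OC)c2c(c1=O)[C@@H](CCCCCc1ccccc1)CC[C@H]2OC | target

Total step count: 12. Longest linear sequence: 11 steps (steps 1, 2 and 4–12; step 3 prepares the cyclobutanone partner).

Steps most likely to fail

Step 5. The α-acetoxyalkyl radical may be oxidised further before it closes, β-scission may take the unsubstituted ring bond, or acetyl migration in 7 may divert the alkoxy radical. The fallback sets out from 3 and comes back at 8; it brings in the C8 oxygen after the ring expansion instead of during it. Bromide 3 is converted as in step 4 (iPrMgCl·LiCl) and added to cyclobutanone (O=C1CCC1) to give 1-(4,5-dimethoxy-6-methylpyridin-3-yl)cyclobutan-1-ol F1. The same AgNO3/K2S2O8/TFA ring expansion, now through a primary radical with no scission choice, should give 3,4-dimethoxy-2-methyl-7,8-dihydroquinolin-5(6H)-one F2. mCPBA then gives 3,4-dimethoxy-2-methyl-5-oxo-5,6,7,8-tetrahydroquinoline 1-oxide F3, and Boekelheide rearrangement in Ac2O at 100 °C (O-acetylation, deprotonation at the ring methylene C8, [3,3] shift) should give acetate 8.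

Step 12. Hydride delivery may show poor facial selectivity, or the cation may lose a proton and then methanol, aromatising the carbocycle. The fallback sets out from 18 and comes back at 19; it replaces substrate control by catalyst control. Dehydration of 18 with Burgess reagent (THF, 50 °C) gives the endocyclic alkene (8R)-1,3,8-trimethoxy-2-methyl-5-(5-phenylpentyl)-7,8-dihydroquinolin-4(1H)-one F4. Asymmetric hydrogenation of this trisubstituted alkene with the monovalent iridium catalyst [Ir(cod)(tBu-PHOX)]BArF (ligand enantiomer chosen for 5S), H2 (50 bar), CH2Cl2, should give 19.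

Step 11. Methyl transfer may stall at the pyridinium salt, or iodide may attack the N–O methyl and return the N-oxide. The fallback sets out from 16 and comes back at 18; it dealkylates first and alkylates second. NaSEt in DMF at 90 °C removes the activated 4-O-methyl group of 16 to give (8R)-1,5-dihydroxy-3,8-dimethoxy-2-methyl-5-(5-phenylpentyl)-5,6,7,8-tetrahydroquinolin-4(1H)-one F5. MeI, K2CO3, DMF, rt then methylates the N-hydroxy group to give 18.

Further compounds
F1 | step 5 | 1-(4,5-dimethoxy-6-methylpyridin-3-yl)cyclobutan-1-ol | COc1c(C)ncc(c1OC)C1(O)CCC1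
F2 | step 5 | 3,4-dimethoxy-2-methyl-7,8-dihydroquinolin-5(6H)-one | COc1c(C)nc2c(c1OC)C(=O)CCC2
F3 | step 5 | 3,4-dimethoxy-2-methyl-5-oxo-5,6,7,8-tetrahydroquinoline 1-oxide | COc1c(C)[n+]([O-])c2c(c1OC)C(=O)CCC2
F4 | step 12 | (8R)-1,3,8-trimethoxy-2-methyl-5-(5-phenylpentyl)-7,8-dihydroquinolin-4(1H)-one | COc1c(C)n(OC)c2c(c1=O)C(CCCCCc1ccccc1)=CC[C@H]2OC
F5 | step 11 | (8R)-1,5-dihydroxy-3,8-dimethoxy-2-methyl-5-(5-phenylpentyl)-5,6,7,8-tetrahydroquinolin-4(1H)-one | COc1c(C)n(O)c2c(c1=O)C(O)(CCCCCc1ccccc1)CC[C@H]2OC
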